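## Analysis of the target

2,3,7-Tribromo-1H-indole (8) is a planar indole: a benzene ring (C3a to C7a) fused to a pyrrole ring (N1, C2, C3), with bromine at C2, C3 and C7 and a free N–H. It has no stereocentre, so the problem is one of regiochemistry and stability. C3 and then C2 are the positions an indole offers to electrophiles by itself, but C7 cannot be brominated selectively while C2, C3, C5 and C6 are free, so the C7 bromine has to arrive with the benzene ring. An N-unsubstituted 2,3-dibromoindole is electron-rich and labile: it is easily oxidised or hydrolysed towards oxindole-type products, it is sensitive to acid, light and silica gel, and its C–Br bonds do not tolerate organolithium reagents, zerovalent palladium or dissolving metals. The two pyrrole-ring bromines should therefore go in last, under mild anhydrous conditions, and the aryl bromide must survive everything before that. The feature on which the plan rests is the ortho relationship of C7–Br and C7a–N, which is the substitution pattern of 2-bromoaniline (1). Because C7 is occupied, C7a has a single free ortho neighbour, the future C3a, so an enamine carbon attached through that nitrogen can be joined to the ring at one position only. Since the target has no carbon substituent at C3, the group that activates this enamine carbon must later be exchangeable for bromine, and a carboxyl group is, by ipso-bromodecarboxylation.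

## Retrosynthetic reasoning

**C2–Br.** The C2–Br bond of 8 is cut first, leading to 3,7-dibromo-1H-indole (7). A 3-bromoindole takes electrophilic bromine at C2, its last open pyrrole position, so this bond needs no directing device. Cutting it first keeps the most labile substitution pattern out of every earlier intermediate.

**C3–Br.** The C3–Br bond of 7 is traced back to the C3–CO2H bond of 7-bromo-1H-indole-3-carboxylic acid (6). Electrophilic bromine attacks C3 ipso to the carboxyl group and the σ-complex decarboxylates in place of losing a proton. The gain is that C3 stays blocked by a stabilising acceptor until the final flask, and that the same reagent then carries 7 on to 8 without isolation. The forward reaction must deliver exactly two bromines to the pyrrole ring, leave the benzene ring alone and exclude moisture.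

**Ester.** Acid 6 comes from ethyl 7-bromo-1H-indole-3-carboxylate (5) by saponification. The ester, not the acid, is carried through ring formation because a free carboxylate would itself be oxidised at an anode. The ester is also the acceptor that stabilises the enamine precursor.

**C3–C3a.** In 5 the bond between C3 and C3a is cut, giving ethyl (2Z)-3-[(2-bromophenyl)amino]prop-2-enoate (3). This is the only ring bond whose disconnection leaves a plain C–H on the arene; cutting N1–C2 or C2–C3 would demand a 1,2,3-trisubstituted benzene with two different functional groups next to the bromine. Both carbons to be joined are nucleophilic, so the forward step is a dehydrogenative coupling that must remove two electrons and two protons. An anode with a halide redox mediator does this, passing through the N-iodo enamine 4, while protons are reduced at the cathode. No low-valent metal is present that could insert into the C7–Br bond. Regiochemistry needs no control, since the bromine leaves one ortho C–H only.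

**N1–C2.** Enamine 3 is cut at the bond between nitrogen and the future C2, giving 2-bromoaniline (1) and ethyl propiolate (2). Conjugate addition of the amino group of 1 to the alkyne of 2 forms this bond in one step with every atom retained. Compound 2 supplies C2, C3 and the carboxyl carbon, and compound 1 supplies the benzene ring, the nitrogen and the C7 bromine.

## Alternatives that were turned down

**Alternative 1: ynamide [2+2+2] benzannulation.**
- Disconnection: the benzene ring is taken apart at C3a–C7a, C4–C5 and C6–C7. This leads back to the nitrogen-tethered diyne N-(but-3-yn-1-yl)-4-methyl-N-[(trimethylsilyl)ethynyl]benzenesulfonamide A1 and acetylene A2.
- Forward key step: the monovalent rhodium catalyst RhCl(PPh3)3 would join the ynamide triple bond, the homopropargyl triple bond and A2 in a [2+2+2] cycloaddition. Both rings close at once to give 1-(4-methylbenzenesulfonyl)-7-(trimethylsilyl)indoline A3, where silicon marks C7 for a later ipso-bromodesilylation.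
- For: three C–C bonds and two rings come from one catalytic step, and the ynamide terminus dictates the position of the C7 substituent. In bond-forming power per step it is clearly stronger than the chosen route.
- Against: A3 carries none of the three bromines and is an N-sulfonyl indoline. Bromodesilylation, dehydrogenation, N-deprotection and double bromination at C2 and C3 all still follow, on top of the several steps that A1 needs (sulfonamide alkylation, copper-catalysed N-alkynylation). The silyl-capped ynamide is hindered towards oxidative cyclisation, and gaseous A2 can trimerise by itself or lose out to dimerisation of A1.
- Comparison: the chosen strategy buys the benzene ring with its bromine in place, reaches the indole oxidation level in the ring-forming step and is about half as long. It gives up convergence, which a target of eight carbons hardly needs.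

**Alternative 2: dibromodiene 6π electrocyclisation.**
- Disconnection: C7–C7a is cut and the benzene ring opened to a pyrrole carrying the other four carbons as a side chain, tert-butyl 3-bromo-4-[(1Z)-4,4-dibromobuta-1,3-dien-1-yl]-1H-pyrrole-1-carboxylate A4.
- Forward key step: irradiation at 365 nm with K2CO3 would drive a 6π electrocyclisation of the triene formed by the pyrrole C4=C5 bond and the two side-chain double bonds. Loss of HBr would then aromatise the ring to tert-butyl 3,7-dibromo-1H-indole-1-carboxylate A5.
- For: the C7 bromine is placed by the mechanism, since one bromine of the dibromoalkene stays on the ring-closing carbon, and the C3 bromine comes in with the pyrrole. A5 is N-protected, so the last bromine could enter C2 by deprotonation and quench. On certainty of bromine placement and on control of the C2 bromination it is as strong as the chosen route or stronger.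
- Against: A4 is a 3,4-disubstituted pyrrole, the pattern pyrrole chemistry delivers least readily, with a Z alkene and a dibromoalkene that need a homologation and a dibromo-olefination. The precursor alone is longer than the whole chosen route. The cyclisation must break pyrrole aromaticity in the intermediate, vinyl and aryl C–Br bonds can homolyse under ultraviolet light, and carbamate removal plus C2 bromination remain.
- Comparison: the chosen strategy puts its one uncertain step second in a four-step sequence on a substrate made in one step, so a failure costs little. Alternative 2 puts its uncertain step at the end of a long linear preparation.

**Alternative 3: aryne amination–bromination.**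
- Disconnection: N1–C7a and C7–Br are cut together as the two ends of an aryne, leading back to N-(tert-butyldimethylsilyl)-2-(2-fluorophenyl)ethan-1-amine A6.
- Forward key step: t-BuLi would deprotonate nitrogen and then the ring position next to fluorine, and loss of LiF would give the aryne. The tethered lithium amide would add to the nearer aryne carbon, forming N1–C7a and the five-membered ring. The aryllithium left at C7 would be brominated by 1,2-dibromotetrachloroethane to give 7-bromo-1-(tert-butyldimethylsilyl)indoline A7.
- For: the C7–Br bond forms exactly where the mechanism leaves the carbanion, a ring and a C–Br bond arise in one flask, and A6 is one silylation from a commercial amine. In overall length it is about equal to the chosen route.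
- Against: A7 is an indoline, so a dehydrogenation must follow, and the aryl bromide rules out palladium-catalysed dehydrogenation, leaving stoichiometric quinone or MnO2 oxidation. The key step needs excess t-BuLi at low temperature and a bulky, weakly nucleophilic N-silyl amide that must outrun addition of t-BuLi to the aryne. The ortho-lithiated N-silyl aniline can also suffer nitrogen-to-carbon silyl migration before the bromine donor arrives, and a protecting group is put on and taken off.
- Comparison: it spends its key step creating a C7–Br bond that the chosen route obtains for nothing from 1. The chosen route needs no organolithium reagent, no protecting group and no separate oxidation-state adjustment, and its carboxyl group keeps C3 blocked until bromine replaces it.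

Key step: step 2

Remark: in step 2 iodine is taken to be delivered first to nitrogen (compound 4); delivery to the α-carbon would pass through the same azaallyl species to the same product, and any E isomer of 3 equilibrates with the Z isomer through its imine tautomer and cyclises alike.

## Route

Step 1
Reactants: 1 2-bromoaniline; 2 ethyl propiolate (ethyl prop-2-ynoate)
Product: 3 ethyl (2Z)-3-[(2-bromophenyl)amino]prop-2-enoate
Conditions: 2 (1.2 equiv), EtOH, 70 °C
Reagents that add atoms: none
Why: Aza-Michael (conjugate) addition of the amino group to the activated alkyne, an addition in which all atoms of both reactants are retained. Protonation in the protic solvent and equilibration through the imine tautomer should favour the Z isomer, which is held by the N–H···O=C hydrogen bond. The ortho bromine lowers the nucleophilicity of nitrogen, hence the warming and the slight excess of 2, and it also disfavours a second addition.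

Step 2
Reactants: 3 ethyl (2Z)-3-[(2-bromophenyl)amino]prop-2-enoate
Product: 5 ethyl 7-bromo-1H-indole-3-carboxylate, via N-iodo enamine 4 (not isolated)
Conditions: KI (1 equiv), dry DMF, undivided cell, graphite anode, Pt cathode, constant current (ca. 2.5 F/mol), 80 °C, N2
Reagents that add atoms: none
Why: Iodide is oxidised at the graphite anode to iodine, which converts the N–H of 3 into the N-iodo enamine 4; the weak N–I bond breaks by homolysis (or ionisation) to a 1-azaallyl radical (or cation) delocalised over N1, C2 and C3. Its carbon terminus C3, further stabilised by the ester, attacks the free ortho carbon of the aryl ring to form C3–C3a, and a second one-electron oxidation with loss of a proton restores the benzene ring, after which the 3H-indole tautomerises to 5. The closest known reaction type is the iodide-mediated anodic dehydrogenative annulation of N-aryl enamino esters to indole-3-carboxylates, used here on an enamine without a substituent at the future C2. The pyrrole ring closes in a 5-endo-trig mode, which is accessible because the reacting carbon and the arene are the two ends of one planar conjugated aza-pentadienyl system (C3, C2, N1, C7a, C3a), so that the closure has the character of an electrocyclisation. No stereocentre is formed, and the alkene geometry of 3 is lost in the azaallyl intermediate. The step needs regioselectivity between the two positions ortho to nitrogen, and the C7 bromine secures it by leaving C3a as the only ortho C–H. It also needs chemoselectivity at both electrodes: under constant current the anode should settle at the iodide/iodine couple, below the potential at which 3 or the ester-deactivated product 5 is oxidised directly, and the Pt cathode should reduce the released protons at a potential far less negative than that of aryl C–Br cleavage. The balance of the step is loss of H2 from 3, with KI returned unchanged.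

Step 3
Reactants: 5 ethyl 7-bromo-1H-indole-3-carboxylate
Product: 6 7-bromo-1H-indole-3-carboxylic acid
Conditions: LiOH·H2O (5 equiv), THF/EtOH/H2O, 60 °C; then 1 M HCl, 0 °C, to pH 3
Reagents that add atoms: lithium hydroxide (as LiOH·H2O), [Li+].[OH-]
Why: Saponification (addition–elimination of hydroxide at the ester carbonyl); excess base and warming are used because an indole-3-carboxylate is a vinylogous carbamate and is partly deprotonated at nitrogen. The aryl bromide is inert to aqueous hydroxide, and cold, mild acidification should precipitate the acid without protodecarboxylation.

Step 4
Reactants: 6 7-bromo-1H-indole-3-carboxylic acid
Product: 8 2,3,7-tribromo-1H-indole, via 3,7-dibromo-1H-indole 7 (not isolated)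
Conditions: NBS (2.05 equiv, two portions), dry DMF, −10 °C to rt, dark, Ar
Reagents that add atoms: N-bromosuccinimide, O=C1CCC(=O)N1Br
Why: Bromodecarboxylation followed by electrophilic aromatic bromination: the first equivalent attacks C3, the most nucleophilic position, ipso to the carboxyl group, and the σ-complex loses CO2 in place of a proton to give 7. The second equivalent brominates 7 at C2, the only remaining pyrrole-ring position, directly or by attack at C3 and 1,2-shift of bromine. The benzene ring is far less nucleophilic and is further deactivated by the C7 bromine, so it should not react with two equivalents at low temperature, and exclusion of moisture should prevent diversion of the brominated σ-complex to oxindoles.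

## Compound list

1 | 2-bromoaniline | Nc1ccccc1Br | starting material
2 | ethyl propiolate (ethyl prop-2-ynoate) | C#CC(=O)OCC | starting material
3 | ethyl (2Z)-3-[(2-bromophenyl)amino]prop-2-enoate | CCOC(=O)/C=C\Nc1ccccc1Br | intermediate
4 | ethyl (2Z)-3-[(2-bromophenyl)(iodo)amino]prop-2-enoate (N-iodo enamine) | CCOC(=O)/C=C\N(I)c1ccccc1Br | intermediate
5 | ethyl 7-bromo-1H-indole-3-carboxylate | CCOC(=O)c1c[nH]c2c(Br)cccc12 | intermediate
6 | 7-bromo-1H-indole-3-carboxylic acid | OC(=O)c1c[nH]c2c(Br)cccc12 | intermediate
7 | 3,7-dibromo-1H-indole | Brc1c[nH]c2c(Br)cccc12 | intermediate
8 | 2,3,7-tribromo-1H-indole | Brc1[nH]c2c(Br)cccc2c1Br | target

## Step count and least certain steps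

Total step count: 4. Longest linear sequence: 4 steps (1 → 3 → 5 → 6 → 8).

**Step 2 (key step).** The most likely failure is that ring closure does not keep pace with consumption of the iodinated enamine. The azaallyl intermediate has no substituent at the future C2 to stabilise it, and the arene carbon to be attacked is inductively deactivated by the bromine meta to it. Dimerisation through the unsubstituted carbon terminus, build-up of an α-iodinated enamine that does not cyclise, or hydrolysis of the imine tautomer by traces of moisture could then take over. A smaller danger is reductive loss of the C7 bromine at the cathode if the proton supply runs low.

Fallback: replace the oxidative C3–C3a coupling by a boron-directed ortho-acylation (Sugasawa indole synthesis); it sets out from 1 and comes back at 7. Compound 1 with BCl3, chloroacetonitrile and AlCl3 in hot 1,2-dichloroethane, followed by hydrolysis of the ketimine with aqueous HCl, should acylate the only free position ortho to nitrogen and give 1-(2-amino-3-bromophenyl)-2-chloroethan-1-one F1. Reduction with NaBH4 in aqueous dioxane at reflux should give 7-bromo-1H-indole F2, by way of the chlorohydrin, N-alkylative ring closure and dehydration. One equivalent of N-bromosuccinimide in DMF at 0 °C should convert this into 7, which then takes the second equivalent as in step 4. The price is that C3 is no longer blocked before the end game.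

**Step 4.** Over-oxidation and decomposition may replace clean double bromination. Capture of the C3-brominated σ-complex by adventitious moisture leads towards oxindole-type products, further electrophilic bromine can enter the benzene ring at C5 or C6, and the N-unsubstituted product may degrade on silica gel or in light during isolation.

Fallback: introduce the C2 bromine by quenching a C2 carbanion of an N-protected indole in place of electrophilic substitution; it sets out from 6 and comes back at 8. One equivalent of N-bromosuccinimide converts 6 into 7, which is now isolated. NaH and benzenesulfonyl chloride in DMF should give 3,7-dibromo-1-(phenylsulfonyl)-1H-indole F3. Lithium diisopropylamide in THF at −78 °C should remove the C2 proton without exchanging the C–Br bonds, and 1,2-dibromotetrachloroethane should brominate the anion to give 2,3,7-tribromo-1-(phenylsulfonyl)-1H-indole F4. Tetrabutylammonium fluoride in warm THF should then cleave the N–S bond to give 8.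

**Step 1.** The addition may be sluggish because the aniline is weakly nucleophilic and hindered by the ortho bromine, so oligomerisation of 2 or a second addition to the product could compete on prolonged heating.

Fallback: replace conjugate addition to the alkyne by an acid-catalysed addition–elimination; it sets out from 1 and comes back at 3. Compound 1 and ethyl (E)-3-ethoxyprop-2-enoate with catalytic trifluoroacetic acid in hot ethanol should give 3 directly with loss of ethanol. No new compound is made on the way (F0).

## Further compounds

F1 | step 2 | 1-(2-amino-3-bromophenyl)-2-chloroethan-1-one | Nc1c(Br)cccc1C(=O)CCl
F2 | step 2 | 7-bromo-1H-indole | Brc1cccc2cc[nH]c12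
F3 | step 4 | 3,7-dibromo-1-(phenylsulfonyl)-1H-indole | Brc1cn(S(=O)(=O)c2ccccc2)c2c(Br)cccc12
F4 | step 4 | 2,3,7-tribromo-1-(phenylsulfonyl)-1H-indole | Brc1c(Br)c2cccc(Br)c2n1S(=O)(=O)c1ccccc1
F0 | step 1 | none | none
A1 | alternative 1 | N-(but-3-yn-1-yl)-4-methyl-N-[(trimethylsilyl)ethynyl]benzenesulfonamide | Cc1ccc(cc1)S(=O)(=O)N(CCC#C)C#C[Si](C)(C)C
A2 | alternative 1 | acetylene | C#C
A3 | alternative 1 | 1-(4-methylbenzenesulfonyl)-7-(trimethylsilyl)indoline | Cc1ccc(cc1)S(=O)(=O)N1CCc2cccc([Si](C)(C)C)c21
A4 | alternative 2 | tert-butyl 3-bromo-4-[(1Z)-4,4-dibromobuta-1,3-dien-1-yl]-1H-pyrrole-1-carboxylate | CC(C)(C)OC(=O)n1cc(Br)c(/C=C\C=C(Br)Br)c1
A5 | alternative 2 | tert-butyl 3,7-dibromo-1H-indole-1-carboxylate | CC(C)(C)OC(=O)n1cc(Br)c2cccc(Br)c12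
A6 | alternative 3 | N-(tert-butyldimethylsilyl)-2-(2-fluorophenyl)ethan-1-amine | CC(C)(C)[Si](C)(C)NCCc1ccccc1F
A7 | alternative 3 | 7-bromo-1-(tert-butyldimethylsilyl)indoline | CC(C)(C)[Si](C)(C)N1CCc2cccc(Br)c21
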